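The ketone carbon, oxolane C3 and C4, the exocyclic CH2 and its hydroxyl oxygen form a γ-hydroxy ketone, so the route stores these five atoms as the lactone ring of a cis-fused 6-aryl-3,7-dioxabicyclo[3.3.0]octan-2-one and makes the aryl–carbonyl bond last. An aryllithium opens this lactone: one operation forms the aryl ketone, frees the primary alcohol without a protecting group and, by methoxide-mediated enolisation in the same flask, moves the epimerisable C3 from the cis ring fusion to the all-trans oxolane. The lactone is built from one carbinol centre set by lipase resolution, relayed through ring-closing metathesis and an anti-selective conjugate addition.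

Key step: step 7

Remark: compounds 1, 4 and 11 are taken as commercial. Oxolane locants throughout are O1, C2 (ring CH2), C3 (carbon bearing the ester or acyl group), C4 (carbon bearing the one-carbon side chain), C5 (aryl-bearing carbon).

Step 1
Reactants: 1 3-(benzyloxy)-4-methoxybenzaldehyde
Product: 2 rac-1-[3-(benzyloxy)-4-methoxyphenyl]prop-2-en-1-ol
Conditions: CH2=CHMgBr, THF, 0 °C; aq. NH4Cl
Reagents that add atoms: vinylmagnesium bromide, C=C[Mg]Br
Why: Grignard 1,2-addition to an aryl aldehyde; the carbinol centre is formed racemic on purpose and resolved in step 2.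

Step 2
Reactants: 2 rac-1-[3-(benzyloxy)-4-methoxyphenyl]prop-2-en-1-ol
Product: 3 (1S)-1-[3-(benzyloxy)-4-methoxyphenyl]prop-2-en-1-ol
Conditions: Novozym 435 (immobilised Candida antarctica lipase B), vinyl acetate, MTBE, 30 °C, stopped just past half conversion; chromatography
Reagents that add atoms: none
Why: Lipase-catalysed kinetic resolution by transesterification: the enzyme should acylate the (R)-alcohol (aryl as large, vinyl as medium group), so the unreacted (S)-alcohol, whose carbinol carbon becomes oxolane C5, should be recovered in high enantiomeric purity.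

Step 3
Reactants: 3 (1S)-1-[3-(benzyloxy)-4-methoxyphenyl]prop-2-en-1-ol; 4 ethyl 2-(bromomethyl)prop-2-enoate
Product: 5 ethyl 2-({[(1S)-1-[3-(benzyloxy)-4-methoxyphenyl]prop-2-en-1-yl]oxy}methyl)prop-2-enoate
Conditions: NaH, THF, 0 °C to rt
Reagents that add atoms: none
Why: Williamson-type O-alkylation of the sodium alkoxide with an allylic bromide (SN2 and SN2′ paths give the same ether); the stereocentre is not involved.

Step 4
Reactants: 5 ethyl 2-({[(1S)-1-[3-(benzyloxy)-4-methoxyphenyl]prop-2-en-1-yl]oxy}methyl)prop-2-enoate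
Product: 6 ethyl (5S)-5-[3-(benzyloxy)-4-methoxyphenyl]-2,5-dihydrofuran-3-carboxylate
Conditions: Grubbs second-generation catalyst (5 mol%), CH2Cl2, 40 °C
Reagents that add atoms: none
Why: Ring-closing metathesis of the vinyl group with the 1,1-disubstituted acrylate unit closes the five-membered 2,5-dihydrofuran with loss of ethene and leaves C5 untouched.

Step 5
Reactants: 6 ethyl (5S)-5-[3-(benzyloxy)-4-methoxyphenyl]-2,5-dihydrofuran-3-carboxylate
Product: 8 ethyl (4S,5S)-5-[3-(benzyloxy)-4-methoxyphenyl]-4-ethenyloxolane-3-carboxylate (C3 epimers), via silyl ketene acetal 7 (not isolated)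
Conditions: CH2=CHMgBr, CuI (20 mol%), TMSCl, THF, −78 to −30 °C; aq. NH4Cl
Reagents that add atoms: vinylmagnesium bromide, C=C[Mg]Br; chlorotrimethylsilane, C[Si](C)(C)Cl (its silyl group stays only in 7)
Why: Copper-catalysed, TMSCl-accelerated conjugate addition of a Grignard reagent to the cyclic enoate: the vinyl group should enter at C4 on the face opposite the neighbouring C5 aryl group (4,5-trans, substrate control), while C3 arises as a mixture on protonation of 7 and is corrected in step 6.

Step 6
Reactants: 8 ethyl (4S,5S)-5-[3-(benzyloxy)-4-methoxyphenyl]-4-ethenyloxolane-3-carboxylate (C3 epimers)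
Product: 10 (1R,5R,6S)-6-[3-(benzyloxy)-4-methoxyphenyl]-3,7-dioxabicyclo[3.3.0]octan-2-one, via hydroxy ester 9 (not isolated)
Conditions: O3, CH2Cl2/MeOH, −78 °C; NaBH4, −78 to 0 °C; work-up, then DBU (0.2 equiv), toluene, 80 °C
Reagents that add atoms: ozone, [O-][O+]=O
Why: Ozonolysis with reductive borohydride work-up turns the vinyl group into CH2OH, and DBU equilibrates C3 through the ester enolate so that the 3,4-cis epimer, the only one able to close the cis-fused bicycle, is drained off by lactonisation, which fixes C3.

Step 7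
Reactants: 10 (1R,5R,6S)-6-[3-(benzyloxy)-4-methoxyphenyl]-3,7-dioxabicyclo[3.3.0]octan-2-one; 11 2-(benzyloxy)-4-bromo-1-methoxybenzene
Product: 14 {(3S,4R,5S)-5-[3-(benzyloxy)-4-methoxyphenyl]-4-(hydroxymethyl)oxolan-3-yl}[3-(benzyloxy)-4-methoxyphenyl]methanone, via aryllithium 12 (not isolated), via cis-hydroxy ketone 13 (not isolated)
Conditions: 11, n-BuLi, THF, −78 °C; add 10, −78 °C; then MeOH, −78 °C to rt; aq. NH4Cl
Reagents that add atoms: n-butyllithium, [Li]CCCC (its lithium stays only in 12)
Why: Bromine–lithium exchange on 11 gives aryllithium 12, which adds to the lactone carbonyl of 10 (acyl substitution; the lithium hemiketalate formed at −78 °C should not release the ketone before the quench, which holds back a second addition), and methanol then frees hydroxy ketone 13 and supplies LiOMe. The closest known reaction type is the opening of γ-lactones by aryllithium reagents to γ-hydroxy aryl ketones, followed by base-mediated epimerisation α to a ketone. No ring is closed: the lactone ring is opened, and the oxolane ring with C4 and C5 is carried through unchanged because neither centre is acidic. C3 is set under thermodynamic control: reversible enolisation of the aryl ketone should move the aroyl group from the cis position forced by the bicycle to the position trans to the C4 hydroxymethyl group, giving the all-trans oxolane. The step needs mono-addition and a clean cis-to-trans shift without β-elimination of the ring oxygen; the first is secured by the tetrahedral intermediate and the low temperature, the second by the poor overlap of the endocyclic C2–O bond with the exocyclic enolate (the reverse of a 5-endo-trig closure).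

Step 8
Reactants: 14 {(3S,4R,5S)-5-[3-(benzyloxy)-4-methoxyphenyl]-4-(hydroxymethyl)oxolan-3-yl}[3-(benzyloxy)-4-methoxyphenyl]methanone
Product: 15 [(3S,4R,5S)-5-(3-hydroxy-4-methoxyphenyl)-4-(hydroxymethyl)oxolan-3-yl](3-hydroxy-4-methoxyphenyl)methanone
Conditions: H2 (1 atm), 10% Pd/C, EtOAc, rt
Reagents that add atoms: none
Why: Catalytic hydrogenolysis of the two aryl benzyl ethers, which should cleave well before the cyclic benzylic ether or the electron-rich aryl ketone is attacked; no stereocentre is touched.

Compound list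
1 | 3-(benzyloxy)-4-methoxybenzaldehyde | COc1ccc(C=O)cc1OCc1ccccc1 | starting material
2 | rac-1-[3-(benzyloxy)-4-methoxyphenyl]prop-2-en-1-ol | COc1ccc(C(O)C=C)cc1OCc1ccccc1 | intermediate
3 | (1S)-1-[3-(benzyloxy)-4-methoxyphenyl]prop-2-en-1-ol | COc1ccc([C@@H](O)C=C)cc1OCc1ccccc1 | intermediate
4 | ethyl 2-(bromomethyl)prop-2-enoate | C=C(CBr)C(=O)OCC | starting material
5 | ethyl 2-({[(1S)-1-[3-(benzyloxy)-4-methoxyphenyl]prop-2-en-1-yl]oxy}methyl)prop-2-enoate | CCOC(=O)C(=C)CO[C@H](c1ccc(OC)c(OCc2ccccc2)c1)C=C | intermediate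
6 | ethyl (5S)-5-[3-(benzyloxy)-4-methoxyphenyl]-2,5-dihydrofuran-3-carboxylate | CCOC(=O)C1=C[C@@H](c2ccc(OC)c(OCc3ccccc3)c2)OC1 | intermediate
7 | O-ethyl O-trimethylsilyl ketene acetal of 8 (4S,5S; not isolated) | CCOC(O[Si](C)(C)C)=C1CO[C@H](c2ccc(OC)c(OCc3ccccc3)c2)[C@H]1C=C | intermediate
8 | ethyl (4S,5S)-5-[3-(benzyloxy)-4-methoxyphenyl]-4-ethenyloxolane-3-carboxylate (C3 epimers) | CCOC(=O)C1CO[C@H](c2ccc(OC)c(OCc3ccccc3)c2)[C@H]1C=C | intermediate
9 | ethyl (4R,5S)-5-[3-(benzyloxy)-4-methoxyphenyl]-4-(hydroxymethyl)oxolane-3-carboxylate (C3 epimers; not isolated) | CCOC(=O)C1CO[C@H](c2ccc(OC)c(OCc3ccccc3)c2)[C@H]1CO | intermediate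
10 | (1R,5R,6S)-6-[3-(benzyloxy)-4-methoxyphenyl]-3,7-dioxabicyclo[3.3.0]octan-2-one (cis-fused, aryl on the convex face) | O=C1[C@H]2CO[C@H](c3ccc(OC)c(OCc4ccccc4)c3)[C@H]2CO1 | intermediate
11 | 2-(benzyloxy)-4-bromo-1-methoxybenzene | COc1ccc(Br)cc1OCc1ccccc1 | starting material
12 | [3-(benzyloxy)-4-methoxyphenyl]lithium (not isolated) | COc1ccc([Li])cc1OCc1ccccc1 | intermediate
13 | {(3R,4R,5S)-5-[3-(benzyloxy)-4-methoxyphenyl]-4-(hydroxymethyl)oxolan-3-yl}[3-(benzyloxy)-4-methoxyphenyl]methanone (3,4-cis; in equilibrium with its cyclic hemiketal; not isolated) | COc1ccc(C(=O)[C@H]2CO[C@H](c3ccc(OC)c(OCc4ccccc4)c3)[C@H]2CO)cc1OCc1ccccc1 | intermediate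
14 | {(3S,4R,5S)-5-[3-(benzyloxy)-4-methoxyphenyl]-4-(hydroxymethyl)oxolan-3-yl}[3-(benzyloxy)-4-methoxyphenyl]methanone (all-trans) | COc1ccc(C(=O)[C@@H]2CO[C@H](c3ccc(OC)c(OCc4ccccc4)c3)[C@H]2CO)cc1OCc1ccccc1 | intermediate
15 | [(3S,4R,5S)-5-(3-hydroxy-4-methoxyphenyl)-4-(hydroxymethyl)oxolan-3-yl](3-hydroxy-4-methoxyphenyl)methanone | COc1ccc(C(=O)[C@@H]2CO[C@H](c3ccc(OC)c(O)c3)[C@H]2CO)cc1O | target

Total step count: 8. Longest linear sequence: 8 steps (1 to 15); aryl bromide 11 enters in step 7.

Steps most likely to fail

Step 7. The tetrahedral intermediate may collapse early and take up a second aryllithium, the lactone may be enolised instead of attacked, or the cis isomer may rest as its cyclic hemiketal so that the epimerisation stalls short of the trans ketone. The fallback sets out from 10 and comes back at 14. Aminolysis of lactone 10 with N,O-dimethylhydroxylamine hydrochloride and i-PrMgCl should give the hydroxy Weinreb amide F1. Silylation with TBSCl and imidazole should give the silyl ether F2. Aryllithium 12 should then stop at the chelated stage and give the cis ketone silyl ether F3. K2CO3 in MeOH should move it to the trans ketone silyl ether F4, where no hemiketal can form, and TBAF in THF should return 14.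

Step 5. Deprotonation of the doubly activated C5–H (benzylic, allylic, next to oxygen) by the Grignard reagent, or 1,2-attack on the ester, may outrun the conjugate addition. The fallback sets out from 6 and comes back at 10. A photochemical Giese addition of the hydroxymethyl radical (MeOH as solvent, benzophenone, 350 nm) under neutral conditions should add CH2OH to C4 anti to the aryl group and give hydroxy ester 9 directly. DBU in toluene should then close 9 to lactone 10 as in step 6. This fallback makes no new compound (F0).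

Step 8. Over-reduction may set in before both benzyl ethers are gone, either hydrogenolysis of the benzylic C5–O bond of the oxolane or reduction of the aryl ketone. The fallback sets out from 14 and comes back at 15. Non-reductive debenzylation with BCl3 and pentamethylbenzene in CH2Cl2 at −78 °C should transfer the benzyl groups to the arene scavenger. This fallback makes no new compound (F0).

Further compounds
F1 | step 7 | (3R,4R,5S)-5-[3-(benzyloxy)-4-methoxyphenyl]-4-(hydroxymethyl)-N-methoxy-N-methyloxolane-3-carboxamide | CON(C)C(=O)[C@H]1CO[C@H](c2ccc(OC)c(OCc3ccccc3)c2)[C@H]1CO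
F2 | step 7 | (3R,4R,5S)-5-[3-(benzyloxy)-4-methoxyphenyl]-4-{[(tert-butyldimethylsilyl)oxy]methyl}-N-methoxy-N-methyloxolane-3-carboxamide | CON(C)C(=O)[C@H]1CO[C@H](c2ccc(OC)c(OCc3ccccc3)c2)[C@H]1CO[Si](C)(C)C(C)(C)C
F3 | step 7 | {(3R,4R,5S)-5-[3-(benzyloxy)-4-methoxyphenyl]-4-{[(tert-butyldimethylsilyl)oxy]methyl}oxolan-3-yl}[3-(benzyloxy)-4-methoxyphenyl]methanone (3,4-cis) | COc1ccc(C(=O)[C@H]2CO[C@H](c3ccc(OC)c(OCc4ccccc4)c3)[C@H]2CO[Si](C)(C)C(C)(C)C)cc1OCc1ccccc1
F4 | step 7 | {(3S,4R,5S)-5-[3-(benzyloxy)-4-methoxyphenyl]-4-{[(tert-butyldimethylsilyl)oxy]methyl}oxolan-3-yl}[3-(benzyloxy)-4-methoxyphenyl]methanone (all-trans) | COc1ccc(C(=O)[C@@H]2CO[C@H](c3ccc(OC)c(OCc4ccccc4)c3)[C@H]2CO[Si](C)(C)C(C)(C)C)cc1OCc1ccccc1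
F0 | step 5 | none | none
F0 | step 8 | none | none
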